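**Plan**

Numbering (labdane type): ring A = C1–C2–C3–C4–C5–C10, ring B = C5–C6–C7–C8–C9–C10. C4 bears CH3 and the 4‑methylpent‑3‑enyl group, C10 and C8 bear CH3, and C9 bears the C11–C15 enoic acid chain.

Retrosynthesis: cut C9–C11 (cross‑coupling at a C9 enol triflate), then C7=C8 (aldol condensation, ring B), then ring A at its two para bonds C2–C3 and C5–C10 (anionic [3+3] annulation).

Enabling feature: C2 and C10 flank C1, and C10 also adjoins C9, which is sp2 in the target. C1 and C9 can therefore both be carbonyls of a 2‑methyl‑1,3‑diketone, which makes C2 and C10 nucleophilic. C3 and C5 flank the quaternary C4, which can carry a formyl group (C3) and an enethioate (C5=C6–C7).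

Forward: geraniol → quaternary aldehyde → aldehyde–enethioate; union with 3‑methylhexane‑2,4‑dione builds ring A in one operation; ring B by aldol condensation; side chain by Suzuki coupling; the helper C1 carbonyl and ring A alkene are then removed.

Stereochemistry: C4 from a Sharpless epoxidation of geraniol, relayed by a stereospecific 1,2‑shift; C5 and C10 from C4 in the chair transition state of the ring‑closing Michael addition; the E enoate from the purchased (E)‑aldehyde ester.

Key step: step 9

**Route**

Step 1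
Reactants: 1 geraniol
Product: 2 [(2R,3R)-3-methyl-3-(4-methylpent-3-en-1-yl)oxiran-2-yl]methanol
Conditions: Ti(OiPr)4 (cat.), D-(−)-diethyl tartrate (cat.), t-BuOOH, 4 Å MS, CH2Cl2, −20 °C
Reagents that add atoms: tert-butyl hydroperoxide, CC(C)(C)OO
Why: Sharpless asymmetric epoxidation, in which the allylic hydroxyl binds the titanium tartrate so that only the 2,3-alkene is epoxidised and the D-tartrate should deliver the (2R,3R) epoxide.

Step 2
Reactants: 2 epoxy alcohol
Product: 3 tert-butyl{[(2R,3R)-3-methyl-3-(4-methylpent-3-en-1-yl)oxiran-2-yl]methoxy}dimethylsilane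
Conditions: TBSCl, imidazole, DMF, 0 → 25 °C
Reagents that add atoms: tert-butyldimethylsilyl chloride, CC(C)(C)[Si](C)(C)Cl
Why: Routine silylation of a primary alcohol, which supplies the silyloxymethyl group needed as the migrating group in step 3.

Step 3
Reactants: 3 epoxy silyl ether
Product: 4 (2R)-2-{[tert-butyl(dimethyl)silyl]oxymethyl}-2,6-dimethylhept-5-enal
Conditions: methylaluminium bis(4-bromo-2,6-di-tert-butylphenoxide) (MABR, 2 equiv), CH2Cl2, −78 °C
Reagents that add atoms: none
Why: Organoaluminium-promoted rearrangement of an epoxy silyl ether (semipinacol-type 1,2-shift), in which the bulky oxophilic Lewis acid opens the epoxide at the tertiary carbon and the silyloxymethyl group migrates anti to the breaking C–O bond, so the epoxide chirality should be transferred with inversion to the quaternary centre (target C4) carrying a formyl arm (future C5) and a CH2OTBS arm (future C3).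

Step 4
Reactants: 5 (diethoxyphosphoryl)acetic acid; 6 ethanethiol
Product: 7 S-ethyl (diethoxyphosphoryl)ethanethioate
Conditions: DCC, DMAP (cat.), CH2Cl2, 0 → 25 °C
Reagents that add atoms: none
Why: Steglich thioesterification of a carboxylic acid with a thiol.

Step 5
Reactants: 4 quaternary aldehyde; 7 thioester phosphonate
Product: 8 S-ethyl (2E,4S)-4-{[tert-butyl(dimethyl)silyl]oxymethyl}-4,8-dimethylnona-2,7-dienethioate
Conditions: NaH, THF, 0 °C; then 4, 0 → 25 °C
Reagents that add atoms: none
Why: Horner–Wadsworth–Emmons olefination, which with a stabilised phosphonate and an α-quaternary aldehyde should give the E enethioate (C5=C6–C7) without touching the non-epimerisable quaternary centre.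

Step 6
Reactants: 8 silyl ether
Product: 9 S-ethyl (2E,4S)-4-(hydroxymethyl)-4,8-dimethylnona-2,7-dienethioate
Conditions: HF·pyridine, pyridine/THF, 0 → 25 °C
Reagents that add atoms: none
Why: Fluoride-mediated desilylation under buffered acidic conditions that leave the thioester and the E-alkene (which cannot lactonise) untouched.

Step 7
Reactants: 9 primary alcohol
Product: 10 S-ethyl (2E,4S)-4-formyl-4,8-dimethylnona-2,7-dienethioate
Conditions: Dess–Martin periodinane, CH2Cl2, 25 °C
Reagents that add atoms: none
Why: Dess–Martin oxidation of a neopentyl alcohol to a non-enolisable aldehyde (C3), with no stereocentre at risk.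

Step 8
Reactants: 11 hexane-2,4-dione
Product: 12 3-methylhexane-2,4-dione
Conditions: MeI, K2CO3, acetone, reflux
Reagents that add atoms: iodomethane, CI
Why: C-alkylation of a 1,3-diketone at its central carbon, which installs the future C10 methyl group.

Step 9
Reactants: 10 aldehyde–enethioate; 12 3-methylhexane-2,4-dione
Product: 15 S-ethyl 2-[3-hydroxy-2,6-dimethyl-2-(4-methylpent-3-en-1-yl)-5-oxo-6-propanoylcyclohexyl]ethanethioate (ring A; 4β-CH3, 5α-H, 10β-CH3; both C3 carbinol epimers), via dilithium dianion of the diketone 13 (not isolated), via open-chain aldol adduct 14 (not isolated)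
Conditions: 12, LDA (2.2 equiv), THF, −78 → 0 °C; then 10, −78 °C; then AcOH (2.2 equiv), −78 → 40 °C (same flask, dilute)
Reagents that add atoms: none
Why: Double deprotonation gives the 1,3-dianion, whose hard terminal carbanion (C2) adds to the non-enolisable formyl carbon C3 faster than to the thioester; after buffering with AcOH the soft lithium diketonate carbon C10 adds to the β-carbon C5 of the enethioate, so the sequence is an anionic [3+3] annulation (aldol addition, then intramolecular Michael addition), the type known for 1,3-dicarbonyl dianions with 1,3-dielectrophiles and for Robinson-type ring construction. Ring A closes 6-exo-trig with the diketonate C1=C10 inside the ring (6-(enolendo)-exo-trig). C5 and C10 are set in a chair-like transition state governed by C4: the larger 4-methylpent-3-enyl group should lie equatorial and anti to the forming C5–C10 bond, the thioester arm on C5 equatorial, and the lithium chelate linking the diketonate oxygens to the thioester carbonyl should hold the propanoyl group equatorial on the side away from C4, leaving the C10 methyl axial (4β-CH3, 5α-H, 10β-CH3). The carbinol centre C3 forms as a mixture and is removed in step 11. The step needs site selectivity (CH3 over CH2 in the second deprotonation; CHO over thioester) and diastereoselectivity at C5/C10; the kinetic preference for the less substituted terminus, the electrophilicity order of the carbonyls and the chelated chair should secure them, and the buffered, near-neutral medium keeps the Michael step downhill.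

Step 10
Reactants: 15 hydroxy diketone thioester
Product: 16 2-[3-hydroxy-2,6-dimethyl-2-(4-methylpent-3-en-1-yl)-5-oxo-6-propanoylcyclohexyl]acetaldehyde (configuration as in 15)
Conditions: Et3SiH, 10% Pd/C, acetone, 25 °C
Reagents that add atoms: none
Why: Fukuyama reduction, which converts a thioester into an aldehyde under neutral conditions that should spare ketones, the free hydroxyl and the trisubstituted alkene.

Step 11
Reactants: 16 keto aldehyde
Product: 17 4,7,8a-trimethyl-4-(4-methylpent-3-en-1-yl)-4a,5-dihydronaphthalene-1,8(4H,8aH)-dione (labdane numbering: 1,9-dione, Δ2 and Δ7; 4β-CH3, 5α-H, 10β-CH3)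
Conditions: p-TsOH·H2O (cat.), benzene, 80 °C, Dean–Stark
Reagents that add atoms: none
Why: Acid-catalysed intramolecular aldol condensation of the ethyl ketone (C8) onto the aldehyde (C7) closes ring B as a cyclohexenone (the only six-membered closure available), and the β-hydroxy ketone in ring A dehydrates to the C2=C3 enone under the same conditions, with no epimerisable stereocentre involved.

Step 12
Reactants: 17 bis-enone
Product: 18 2,5,8a-trimethyl-5-(4-methylpent-3-en-1-yl)-8-oxo-3,4,4a,5,8,8a-hexahydronaphthalen-1-yl trifluoromethanesulfonate (C9 enol triflate, C8=C9; ring A enone retained; configuration as in 17)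
Conditions: L-Selectride (1.05 equiv), THF, −78 °C; then PhNTf2, −78 → 0 °C
Reagents that add atoms: N-phenylbis(trifluoromethanesulfonimide), O=S(=O)(N(c1ccccc1)S(=O)(=O)C(F)(F)F)C(F)(F)F
Why: Conjugate reduction with enolate trapping, in which the bulky hydride should add to the unhindered β-carbon C7 of the ring B enone rather than the neopentyl β-carbon C3 of the ring A enone, and the regiodefined C8=C9 enolate is triflated while the ring A enone, lacking α′- and γ-hydrogens, cannot enolise.

Step 13
Reactants: 19 ethyl (2E)-3-methyl-4-oxobut-2-enoate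
Product: 20 ethyl (2E)-3-methylpenta-2,4-dienoate
Conditions: Ph3PCH3Br, KOtBu, THF, 0 °C
Reagents that add atoms: methyltriphenylphosphonium bromide, C[P+](c1ccccc1)(c1ccccc1)c1ccccc1.[Br-]
Why: Wittig methylenation of the aldehyde, which leaves the existing E-trisubstituted enoate geometry unchanged.

Step 14
Reactants: 18 enol triflate; 20 dienoate
Product: 22 ethyl (2E)-3-methyl-5-[2,5,8a-trimethyl-5-(4-methylpent-3-en-1-yl)-8-oxo-3,4,4a,5,8,8a-hexahydronaphthalen-1-yl]pent-2-enoate (configuration as in 17), via alkyl-9-BBN borane 21 (not isolated)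
Conditions: 20, 9-BBN, THF, 0 → 25 °C; then 18, PdCl2(dppf) (cat.), AsPh3, Cs2CO3, DMF/H2O, 50 °C
Reagents that add atoms: none
Why: Anti-Markovnikov hydroboration of the terminal vinyl group followed by B-alkyl Suzuki–Miyaura coupling with the enol triflate forms C9–C11 and fixes the tetrasubstituted C8=C9 alkene, with the E enoate carried through unchanged.

Step 15
Reactants: 22 enone ester
Product: 24 ethyl (2E)-3-methyl-5-[2,5,8a-trimethyl-5-(4-methylpent-3-en-1-yl)-3,4,4a,5,6,8a-hexahydronaphthalen-1-yl]pent-2-enoate (labdane Δ1 alkene, CH2 at C3; configuration as in 17), via tosylhydrazone 23 (not isolated)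
Conditions: TsNHNH2, PPTS (cat.), EtOH, 60 °C; evaporate; catecholborane, CHCl3, 0 °C; then NaOAc·3H2O, 60 °C
Reagents that add atoms: none
Why: Tosylhydrazone reduction with alkene transposition, in which the only ketone (C1) condenses, hydride adds to C=N, and loss of sulfinate gives an allylic diazene that expels N2 by retro-ene hydrogen transfer to C3, removing the helper oxygen while ester and other alkenes are untouched.

Step 16
Reactants: 24 triene ester
Product: 25 ethyl (2E)-3-methyl-5-[(4aS,5S,8aS)-2,5,8a-trimethyl-5-(4-methylpent-3-en-1-yl)-3,4,4a,5,6,7,8,8a-octahydronaphthalen-1-yl]pent-2-enoate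
Conditions: dipotassium azodicarboxylate, AcOH, MeOH, 25 °C
Reagents that add atoms: none
Why: Diimide reduction, which should saturate the cis-disubstituted C1=C2 ring alkene far faster than the trisubstituted, tetrasubstituted or conjugated alkenes.

Step 17
Reactants: 25 ethyl ester
Product: 26 (2E)-3-methyl-5-[(4aS,5S,8aS)-2,5,8a-trimethyl-5-(4-methylpent-3-en-1-yl)-3,4,4a,5,6,7,8,8a-octahydronaphthalen-1-yl]pent-2-enoic acid (target)
Conditions: LiOH·H2O, THF/MeOH/H2O, 40 °C; then 1 M HCl
Reagents that add atoms: lithium hydroxide, [Li+].[OH-]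
Why: Saponification of the ethyl ester under mild conditions that should not isomerise the β,β-disubstituted E enoate.

**Compound list**

1 | geraniol | CC(C)=CCC/C(C)=C/CO | starting material
2 | [(2R,3R)-3-methyl-3-(4-methylpent-3-en-1-yl)oxiran-2-yl]methanol | OC[C@H]1O[C@]1(C)CCC=C(C)C | intermediate
3 | tert-butyl{[(2R,3R)-3-methyl-3-(4-methylpent-3-en-1-yl)oxiran-2-yl]methoxy}dimethylsilane | CC(C)(C)[Si](C)(C)OC[C@H]1O[C@]1(C)CCC=C(C)C | intermediate
4 | (2R)-2-{[tert-butyl(dimethyl)silyl]oxymethyl}-2,6-dimethylhept-5-enal | O=C[C@@](C)(CO[Si](C)(C)C(C)(C)C)CCC=C(C)C | intermediate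
5 | (diethoxyphosphoryl)acetic acid | CCOP(=O)(OCC)CC(=O)O | starting material
6 | ethanethiol | CCS | starting material
7 | S-ethyl (diethoxyphosphoryl)ethanethioate | CCOP(=O)(OCC)CC(=O)SCC | intermediate
8 | S-ethyl (2E,4S)-4-{[tert-butyl(dimethyl)silyl]oxymethyl}-4,8-dimethylnona-2,7-dienethioate | CCSC(=O)/C=C/[C@@](C)(CO[Si](C)(C)C(C)(C)C)CCC=C(C)C | intermediate
9 | S-ethyl (2E,4S)-4-(hydroxymethyl)-4,8-dimethylnona-2,7-dienethioate | CCSC(=O)/C=C/[C@@](C)(CO)CCC=C(C)C | intermediate
10 | S-ethyl (2E,4S)-4-formyl-4,8-dimethylnona-2,7-dienethioate | CCSC(=O)/C=C/[C@@](C)(C=O)CCC=C(C)C | intermediate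
11 | hexane-2,4-dione | CCC(=O)CC(C)=O | starting material
12 | 3-methylhexane-2,4-dione | CCC(=O)C(C)C(C)=O | intermediate
13 | dilithium 3-methylhexa-1,3-diene-2,4-diolate (dianion of 12) | [Li+].[Li+].C=C([O-])C(C)=C([O-])CC | intermediate
14 | S-ethyl (2E)-4-(1-hydroxy-4-methyl-3,5-dioxoheptyl)-4,8-dimethylnona-2,7-dienethioate (C4 as in 10; carbinol and C10 unassigned) | CCC(=O)C(C)C(=O)CC(O)[C@@](C)(CCC=C(C)C)/C=C/C(=O)SCC | intermediate
15 | S-ethyl 2-[3-hydroxy-2,6-dimethyl-2-(4-methylpent-3-en-1-yl)-5-oxo-6-propanoylcyclohexyl]ethanethioate (4β-CH3, 5α-H, 10β-CH3; C3 epimers) | CCC(=O)[C@@]1(C)C(=O)CC(O)[C@@](C)(CCC=C(C)C)[C@@H]1CC(=O)SCC | intermediate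
16 | 2-[3-hydroxy-2,6-dimethyl-2-(4-methylpent-3-en-1-yl)-5-oxo-6-propanoylcyclohexyl]acetaldehyde | CCC(=O)[C@@]1(C)C(=O)CC(O)[C@@](C)(CCC=C(C)C)[C@@H]1CC=O | intermediate
17 | 4,7,8a-trimethyl-4-(4-methylpent-3-en-1-yl)-4a,5-dihydronaphthalene-1,8(4H,8aH)-dione | O=C1C=C[C@@](C)(CCC=C(C)C)[C@@H]2CC=C(C)C(=O)[C@@]12C | intermediate
18 | 2,5,8a-trimethyl-5-(4-methylpent-3-en-1-yl)-8-oxo-3,4,4a,5,8,8a-hexahydronaphthalen-1-yl trifluoromethanesulfonate | O=C1C=C[C@@](C)(CCC=C(C)C)[C@@H]2CCC(C)=C(OS(=O)(=O)C(F)(F)F)[C@@]12C | intermediate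
19 | ethyl (2E)-3-methyl-4-oxobut-2-enoate | CCOC(=O)/C=C(\C)C=O | starting material
20 | ethyl (2E)-3-methylpenta-2,4-dienoate | CCOC(=O)/C=C(\C)C=C | intermediate
21 | ethyl (2E)-5-(9-borabicyclo[3.3.1]nonan-9-yl)-3-methylpent-2-enoate | CCOC(=O)/C=C(\C)CCB1C2CCCC1CCC2 | intermediate
22 | ethyl (2E)-3-methyl-5-[2,5,8a-trimethyl-5-(4-methylpent-3-en-1-yl)-8-oxo-3,4,4a,5,8,8a-hexahydronaphthalen-1-yl]pent-2-enoate | O=C1C=C[C@@](C)(CCC=C(C)C)[C@@H]2CCC(C)=C(CC/C(C)=C/C(=O)OCC)[C@@]12C | intermediate
23 | 4-methylbenzenesulfonylhydrazone of 22 at the ring ketone | Cc1ccc(cc1)S(=O)(=O)NN=C1C=C[C@@](C)(CCC=C(C)C)[C@@H]2CCC(C)=C(CC/C(C)=C/C(=O)OCC)[C@@]12C | intermediate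
24 | ethyl (2E)-3-methyl-5-[2,5,8a-trimethyl-5-(4-methylpent-3-en-1-yl)-3,4,4a,5,6,8a-hexahydronaphthalen-1-yl]pent-2-enoate | C1=CC[C@@](C)(CCC=C(C)C)[C@@H]2CCC(C)=C(CC/C(C)=C/C(=O)OCC)[C@@]12C | intermediate
25 | ethyl (2E)-3-methyl-5-[(4aS,5S,8aS)-2,5,8a-trimethyl-5-(4-methylpent-3-en-1-yl)-3,4,4a,5,6,7,8,8a-octahydronaphthalen-1-yl]pent-2-enoate | CC(C)=CCC[C@]1(C)CCC[C@]2(C)C(CC/C(C)=C/C(=O)OCC)=C(C)CC[C@@H]12 | intermediate
26 | (2E)-3-methyl-5-[(4aS,5S,8aS)-2,5,8a-trimethyl-5-(4-methylpent-3-en-1-yl)-3,4,4a,5,6,7,8,8a-octahydronaphthalen-1-yl]pent-2-enoic acid | CC(C)=CCC[C@]1(C)CCC[C@]2(C)C(CC/C(C)=C/C(=O)O)=C(C)CC[C@@H]12 | target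

**Step count**

Total: 17 steps. Longest linear sequence: 14 steps (1, 2, 3, 5, 6, 7, 9, 10, 11, 12, 14, 15, 16, 17).

**Steps most likely to fail**

1. Step 9. The ring-closing Michael addition may proceed with poor facial selectivity at C10 (propanoyl ending axial instead of methyl) or at C5 relative to C4, and the second deprotonation may occur partly at the ethyl CH2. The fallback replaces one-pot chelate control by a Lewis-acid union followed by catalyst-controlled closure; it sets out from 10 and 12 and returns at 15. Compound 12 would be silylated twice (TMSCl/Et3N, then LDA/TMSCl) to 3-methyl-2,4-bis(trimethylsilyloxy)hexa-1,3-diene F1. A TiCl4-mediated Mukaiyama aldol of its terminal CH2 with 10 at −78 °C would give, after work-up, the open-chain adduct 14, now isolated. Compound 14 would then be cyclised with a chiral bifunctional tertiary amine–squaramide catalyst, its antipode chosen to match C4, to give 15.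

2. Step 12. The hydride may also attack the ring A enone (1,2- or 1,4-), so that the two enones are not told apart. The fallback reduces both on purpose and differentiates at the palladium stage; it sets out from 17 and returns at 24, skipping step 15. Li/NH3 reduction of both enones and trapping with PhNTf2 would give 2,5,8a-trimethyl-5-(4-methylpent-3-en-1-yl)-3,4,4a,5,6,8a-hexahydronaphthalene-1,8-diyl bis(trifluoromethanesulfonate) F2. Pd(OAc)2/PPh3 with HCO2H/Bu3N should hydrogenolyse the less hindered trisubstituted triflate to give 2,5,8a-trimethyl-5-(4-methylpent-3-en-1-yl)-3,4,4a,5,6,8a-hexahydronaphthalen-1-yl trifluoromethanesulfonate F3. Suzuki coupling of F3 with borane 21 would then give 24.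

3. Step 14. Oxidative addition at the tetrasubstituted triflate flanked by a quaternary carbon may be slow, and the functionalised alkylborane may undergo protodeboronation or β-hydride elimination. The fallback couples a simple alkylzinc and builds the enoate afterwards; it sets out from 18 and returns at 22. Negishi coupling with but-3-enylzinc bromide would give 8-(but-3-en-1-yl)-4,7,8a-trimethyl-4-(4-methylpent-3-en-1-yl)-4a,5,6,8a-tetrahydronaphthalen-1(4H)-one F4. Wacker oxidation of the terminal alkene would give 4,7,8a-trimethyl-4-(4-methylpent-3-en-1-yl)-8-(3-oxobutyl)-4a,5,6,8a-tetrahydronaphthalen-1(4H)-one F5. Horner–Wadsworth–Emmons reaction of the methyl ketone with triethyl phosphonoacetate would give 22, the minor Z isomer being separated.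

**Further compounds**

F1 | step 9 | 3-methyl-2,4-bis(trimethylsilyloxy)hexa-1,3-diene | C=C(O[Si](C)(C)C)C(C)=C(CC)O[Si](C)(C)C
F2 | step 12 | 2,5,8a-trimethyl-5-(4-methylpent-3-en-1-yl)-3,4,4a,5,6,8a-hexahydronaphthalene-1,8-diyl bis(trifluoromethanesulfonate) | O=S(=O)(OC1=CC[C@@](C)(CCC=C(C)C)[C@@H]2CCC(C)=C(OS(=O)(=O)C(F)(F)F)[C@@]12C)C(F)(F)F
F3 | step 12 | 2,5,8a-trimethyl-5-(4-methylpent-3-en-1-yl)-3,4,4a,5,6,8a-hexahydronaphthalen-1-yl trifluoromethanesulfonate | C1=CC[C@@](C)(CCC=C(C)C)[C@@H]2CCC(C)=C(OS(=O)(=O)C(F)(F)F)[C@@]12C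
F4 | step 14 | 8-(but-3-en-1-yl)-4,7,8a-trimethyl-4-(4-methylpent-3-en-1-yl)-4a,5,6,8a-tetrahydronaphthalen-1(4H)-one | O=C1C=C[C@@](C)(CCC=C(C)C)[C@@H]2CCC(C)=C(CCC=C)[C@@]12C
F5 | step 14 | 4,7,8a-trimethyl-4-(4-methylpent-3-en-1-yl)-8-(3-oxobutyl)-4a,5,6,8a-tetrahydronaphthalen-1(4H)-one | O=C1C=C[C@@](C)(CCC=C(C)C)[C@@H]2CCC(C)=C(CCC(C)=O)[C@@]12C
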